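**Strategy.** The plan cuts the upper pyran ring C at two bonds, C3–C4 and O1–C2. What is left on ring A, the O1 phenol next to a benzylic C4 that already carries C8' of the lower catechin 3-O-gallate unit (rings D, F and E), is an ortho-quinone methide in disguise. C2–C3 with ring B and the upper gallate is an (E)-enol ester. A single acid-catalysed inverse-demand [4+2] union closes ring C, makes both bonds and sets C2, C3 and C4, with the hindered C3 ester in place from the start. The precursor is a per-benzylated diaryl carbinol: its CH(OH) carbon links a 2-hydroxy-4,6-bis(benzyloxy)phenyl ring to C8' of benzylated (+)-catechin gallate.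

Key step: step 8

Remark: the target is read as procyanidin B3 3,3'-di-O-gallate (upper unit 2R,3S,4S with a 2,3-trans-3,4-trans ring C, lower unit 2R,3S); the diaryl carbinol is made and used as both epimers at its CH(OH) carbon (one is drawn) because that carbon becomes planar in the key step, and the acid enantiomer used there is whichever proves matched with the lower unit.

**Step 1**
Reactants: 1 (+)-catechin
Product: 2 5,7,3',4'-tetra-O-benzyl-(+)-catechin
Conditions: BnBr (4.4 equiv), K2CO3, DMF, 0 °C to rt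
Reagents that add atoms: benzyl bromide, BrCc1ccccc1
Why: Williamson etherification under carbonate alkylates only the four phenols and leaves the secondary C3 alcohol free, and at or below room temperature ring C does not open, so C2 and C3 keep their configuration.

**Step 2**
Reactants: 2 5,7,3',4'-tetra-O-benzyl-(+)-catechin; 3 3,4,5-tris(benzyloxy)benzoic acid
Product: 4 5,7,3',4'-tetra-O-benzyl-(+)-catechin 3-O-[3,4,5-tris(benzyloxy)benzoate]
Conditions: N,N'-dicyclohexylcarbodiimide (DCC), 4-(dimethylamino)pyridine (DMAP, cat.), CH2Cl2, rt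
Reagents that add atoms: none
Why: Steglich esterification with DMAP as acyl-transfer catalyst acylates the equatorial C3 alcohol without touching a stereocentre.

**Step 3**
Reactants: 4 5,7,3',4'-tetra-O-benzyl-(+)-catechin 3-O-[3,4,5-tris(benzyloxy)benzoate]
Product: 6 8-formyl-5,7,3',4'-tetra-O-benzyl-(+)-catechin 3-O-[3,4,5-tris(benzyloxy)benzoate], via C8 dimethyliminium dichlorophosphate 5 (not isolated)
Conditions: POCl3, DMF, 0 to 60 °C; then aq NaOAc, rt
Reagents that add atoms: N,N-dimethylformamide, CN(C)C=O; water, O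
Why: Vilsmeier–Haack formylation is an electrophilic aromatic substitution that selects the only ring with three oxygen donors and, within it, C8 (the later C8'), which lies between the ring oxygen and one benzyloxy group and is less crowded than C6 between two benzyloxy groups; the ester and the benzyl ethers are inert.

**Step 4**
Reactants: 6 8-formyl-5,7,3',4'-tetra-O-benzyl-(+)-catechin 3-O-[3,4,5-tris(benzyloxy)benzoate]; 7 3,5-bis(benzyloxy)phenol
Product: 9 8-{[2-hydroxy-4,6-bis(benzyloxy)phenyl](hydroxy)methyl}-5,7,3',4'-tetra-O-benzyl-(+)-catechin 3-O-[3,4,5-tris(benzyloxy)benzoate] (both carbinol epimers), via bromomagnesium 3,5-bis(benzyloxy)phenolate 8 (not isolated)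
Conditions: 7 (1.15 equiv), EtMgBr (1.1 equiv), Et2O, 0 °C; solvent change to CH2Cl2; 6, 0 °C to rt; pH 7 phosphate buffer
Reagents that add atoms: none
Why: In this Casiraghi-type ortho-hydroxyalkylation the magnesium phenolate binds the aldehyde oxygen in a non-coordinating solvent and delivers the carbonyl carbon to the ortho position through a six-membered chelate (the two ortho positions are equivalent), while the phenolate is too weak a nucleophile to attack the hindered aryl esters and the new carbinol centre needs no control.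

**Step 5**
Reactants: 10 3,4-bis(benzyloxy)benzaldehyde
Product: 11 1,2-bis(benzyloxy)-4-ethynylbenzene
Conditions: dimethyl (1-diazo-2-oxopropyl)phosphonate, K2CO3, MeOH/THF, 0 °C to rt
Reagents that add atoms: dimethyl (1-diazo-2-oxopropyl)phosphonate, COP(=O)(OC)C(=[N+]=[N-])C(C)=O
Why: Seyferth–Gilbert homologation in its Ohira–Bestmann form converts the non-enolisable aryl aldehyde into the terminal alkyne under carbonate/methanol conditions that benzyl ethers tolerate.

**Step 6**
Reactants: 11 1,2-bis(benzyloxy)-4-ethynylbenzene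
Product: 13 potassium (E)-[2-(3,4-bis(benzyloxy)phenyl)ethenyl]trifluoroborate, via (E)-alkenyl pinacol boronate 12 (not isolated)
Conditions: pinacolborane, Cp2Zr(H)Cl (5 mol %), Et3N (10 mol %), CH2Cl2, rt; then KHF2, MeOH/H2O, rt
Reagents that add atoms: pinacolborane, CC1(C)OBOC1(C)C; potassium hydrogen difluoride, [K+].[F-].F
Why: Zirconocene-catalysed hydroboration of the terminal alkyne is a syn, anti-Markovnikov addition of H–B that gives only the (E)-alkenyl boronate, and KHF2 turns it with retention of geometry into the crystalline, air-stable trifluoroborate.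

**Step 7**
Reactants: 13 potassium (E)-[2-(3,4-bis(benzyloxy)phenyl)ethenyl]trifluoroborate; 3 3,4,5-tris(benzyloxy)benzoic acid
Product: 14 (E)-2-[3,4-bis(benzyloxy)phenyl]ethenyl 3,4,5-tris(benzyloxy)benzoate
Conditions: CuBr (10 mol %), DMAP (20 mol %), 4 Å MS, O2 (1 atm), MeCN, 60 °C
Reagents that add atoms: none
Why: Chan–Lam-type oxidative C–O coupling of an alkenyl trifluoroborate with a carboxylic acid runs through transmetalation to copper and reductive elimination at the sp2 carbon, so the (E) geometry is retained and the enol ester forms under nearly neutral conditions.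

**Step 8**
Reactants: 9 diaryl carbinol (both epimers); 14 (E)-2-[3,4-bis(benzyloxy)phenyl]ethenyl 3,4,5-tris(benzyloxy)benzoate
Product: 16 tetradeca-O-benzyl procyanidin B3 3,3'-di-O-gallate, via ring A ortho-quinone methide 15 (not isolated)
Conditions: 14 (3 equiv), 3,3'-bis(2,4,6-triisopropylphenyl)-1,1'-binaphthyl-2,2'-diyl N-triflylphosphoramide (10 mol %, of the handedness required for 16), 5 Å MS, CH2Cl2, −40 to 0 °C, 9 added over 6 h
Reagents that add atoms: none
Why: Proposed new method: the strong chiral Brønsted acid ionises the doubly activated carbinol to a diarylmethyl cation that stands in equilibrium, as a hydrogen-bonded chiral ion pair, with ortho-quinone methide 15, and the enol ester adds to C4 through its oxygen-bearing carbon in an inverse-demand, strongly asynchronous [4+2] process in which O1 then closes on C2. The closest known reaction type is the chiral N-triflylphosphoramide-catalysed hetero-Diels–Alder reaction of ortho-quinone methides, generated from 2-hydroxybenzhydrols, with styrenes, in which only the electrophile is activated and β-substituted styrenes give 2,3-trans flavans; an enol ester as the two-carbon partner is the untested element. Ring C is closed in the intermolecular [4+2] mode, and in the stepwise limit its second bond forms by 6-exo-trig attack of the ring A oxygen on the benzylic C2 cation stabilised by ring B. The trans C2/C3 relation follows from suprafacial addition across the (E) alkene, and the trans C3/C4 relation from the transition state with ring B endo and the lower unit anti to the C8a oxygen, which is the all-equatorial closure. The 4S sense at C4 is set by the face of the planar methide that the chiral phosphoramide anion leaves open, reinforced or opposed by the (2R,3S) lower unit, so both acid enantiomers are to be tried and a wrong-face adduct is a separable diastereomer. The step needs C3-to-C4 regiochemistry, which the 4-benzyloxy group of ring B secures because it stabilises charge at C2 far better than an acyloxy oxygen could at C3, and it needs the methide to be trapped by the alkene and not by the electron-rich phenol ring of unreacted carbinol, which slow addition of 9 to excess 14 secures.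

**Step 9**
Reactants: 16 tetradeca-O-benzyl procyanidin B3 3,3'-di-O-gallate
Product: 17 procyanidin B3 3,3'-di-O-gallate (CNP0281991.3)
Conditions: H2 (1 atm), Pd(OH)2/C, THF/MeOH/H2O, rt
Reagents that add atoms: none
Why: Hydrogenolysis of benzyl ethers over Pd(OH)2/C cleaves all fourteen O–CH2Ph bonds under neutral conditions at room temperature, which spare the aryl esters, the acid-labile C4–C8' bond and every stereocentre.

**Compound list**

1 | (+)-catechin, (2R,3S) | O[C@H]1Cc2c(O)cc(O)cc2O[C@@H]1c1ccc(O)c(O)c1 | starting material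
2 | 5,7,3',4'-tetra-O-benzyl-(+)-catechin, (2R,3S) | O[C@H]1Cc2c(OCc9ccccc9)cc(OCc9ccccc9)cc2O[C@@H]1c1ccc(OCc9ccccc9)c(OCc9ccccc9)c1 | intermediate
3 | 3,4,5-tris(benzyloxy)benzoic acid | OC(=O)c1cc(OCc2ccccc2)c(OCc2ccccc2)c(OCc2ccccc2)c1 | starting material
4 | 5,7,3',4'-tetra-O-benzyl-(+)-catechin 3-O-[3,4,5-tris(benzyloxy)benzoate], (2R,3S) | O=C(O[C@H]1Cc2c(OCc9ccccc9)cc(OCc9ccccc9)cc2O[C@@H]1c1ccc(OCc9ccccc9)c(OCc9ccccc9)c1)c1cc(OCc9ccccc9)c(OCc9ccccc9)c(OCc9ccccc9)c1 | intermediate
5 | C8 N,N-dimethyliminium dichlorophosphate of 4 (ArCH=NMe2+ at C8; not isolated) | C[N+](C)=Cc1c(OCc9ccccc9)cc(OCc9ccccc9)c2c1O[C@H](c1ccc(OCc9ccccc9)c(OCc9ccccc9)c1)[C@@H](OC(=O)c1cc(OCc9ccccc9)c(OCc9ccccc9)c(OCc9ccccc9)c1)C2.[O-]P(=O)(Cl)Cl | intermediate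
6 | 8-formyl-5,7,3',4'-tetra-O-benzyl-(+)-catechin 3-O-[3,4,5-tris(benzyloxy)benzoate], (2R,3S) | O=Cc1c(OCc9ccccc9)cc(OCc9ccccc9)c2c1O[C@H](c1ccc(OCc9ccccc9)c(OCc9ccccc9)c1)[C@@H](OC(=O)c1cc(OCc9ccccc9)c(OCc9ccccc9)c(OCc9ccccc9)c1)C2 | intermediate
7 | 3,5-bis(benzyloxy)phenol | Oc1cc(OCc2ccccc2)cc(OCc2ccccc2)c1 | starting material
8 | bromomagnesium 3,5-bis(benzyloxy)phenolate (not isolated) | Br[Mg]Oc1cc(OCc2ccccc2)cc(OCc2ccccc2)c1 | intermediate
9 | diaryl carbinol: 8-{[2-hydroxy-4,6-bis(benzyloxy)phenyl](hydroxy)methyl}-5,7,3',4'-tetra-O-benzyl-(+)-catechin 3-O-[3,4,5-tris(benzyloxy)benzoate]; both epimers at CH(OH), one drawn | O[C@H](c2c(OCc9ccccc9)cc(OCc9ccccc9)c3c2O[C@H](c7ccc(OCc9ccccc9)c(OCc9ccccc9)c7)[C@@H](OC(=O)c8cc(OCc9ccccc9)c(OCc9ccccc9)c(OCc9ccccc9)c8)C3)c2c(OCc9ccccc9)cc(OCc9ccccc9)cc2O | intermediate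
10 | 3,4-bis(benzyloxy)benzaldehyde | O=Cc1ccc(OCc2ccccc2)c(OCc2ccccc2)c1 | starting material
11 | 1,2-bis(benzyloxy)-4-ethynylbenzene | C#Cc1ccc(OCc9ccccc9)c(OCc9ccccc9)c1 | intermediate
12 | (E)-2-[2-(3,4-bis(benzyloxy)phenyl)ethenyl]-4,4,5,5-tetramethyl-1,3,2-dioxaborolane (not isolated) | CC1(C)OB(/C=C/c2ccc(OCc9ccccc9)c(OCc9ccccc9)c2)OC1(C)C | intermediate
13 | potassium (E)-[2-(3,4-bis(benzyloxy)phenyl)ethenyl]trifluoroborate | [K+].F[B-](F)(F)/C=C/c1ccc(OCc9ccccc9)c(OCc9ccccc9)c1 | intermediate
14 | (E)-2-[3,4-bis(benzyloxy)phenyl]ethenyl 3,4,5-tris(benzyloxy)benzoate | O=C(O/C=C/c7ccc(OCc9ccccc9)c(OCc9ccccc9)c7)c8cc(OCc9ccccc9)c(OCc9ccccc9)c(OCc9ccccc9)c8 | intermediate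
15 | ring A ortho-quinone methide: (E)-3,5-bis(benzyloxy)-6-(arylmethylidene)cyclohexa-2,4-dien-1-one, aryl = C8 of the flavan of 4, drawn with that aryl anti to the carbonyl (not isolated) | O=C1C=C(OCc9ccccc9)C=C(OCc9ccccc9)/C1=C\c1c(OCc9ccccc9)cc(OCc9ccccc9)c2c1O[C@H](c1ccc(OCc9ccccc9)c(OCc9ccccc9)c1)[C@@H](OC(=O)c1cc(OCc9ccccc9)c(OCc9ccccc9)c(OCc9ccccc9)c1)C2 | intermediate
16 | tetradeca-O-benzyl procyanidin B3 3,3'-di-O-gallate; upper unit (2R,3S,4S), lower unit (2R,3S), C4–C8' bond | O=C(O[C@H]1[C@H](c2c(OCc9ccccc9)cc(OCc9ccccc9)c3c2O[C@H](c7ccc(OCc9ccccc9)c(OCc9ccccc9)c7)[C@@H](OC(=O)c8cc(OCc9ccccc9)c(OCc9ccccc9)c(OCc9ccccc9)c8)C3)c2c(OCc9ccccc9)cc(OCc9ccccc9)cc2O[C@@H]1c7ccc(OCc9ccccc9)c(OCc9ccccc9)c7)c8cc(OCc9ccccc9)c(OCc9ccccc9)c(OCc9ccccc9)c8 | intermediate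
17 | procyanidin B3 3,3'-di-O-gallate, (+)-catechin 3-O-gallate-(4α→8)-(+)-catechin 3-O-gallate; upper unit (2R,3S,4S), lower unit (2R,3S) | O=C(O[C@H]1[C@H](c2c(O)cc(O)c3c2O[C@H](c2ccc(O)c(O)c2)[C@@H](OC(=O)c2cc(O)c(O)c(O)c2)C3)c2c(O)cc(O)cc2O[C@@H]1c1ccc(O)c(O)c1)c1cc(O)c(O)c(O)c1 | target

**Totals.** Total step count: 9. Longest linear sequence: 6 steps (steps 1, 2, 3, 4, 8, 9).

**Steps most likely to fail**

Step 8. The stabilised methide may add the weakly nucleophilic enol ester too slowly, so that self-alkylation by unreacted carbinol or acyl transfer from the enol ester takes over, and the face of C4 may be poorly differentiated. The fallback uses known flavan-3-ol coupling chemistry, sets out from 2 and 3 and returns at 16. Compound 2 would be oxidised at C4 with 2,3-dichloro-5,6-dicyano-1,4-benzoquinone in CH2Cl2 in the presence of 2-ethoxyethanol to give (2R,3S,4S)-4-(2-ethoxyethoxy)-5,7,3',4'-tetra-O-benzylcatechin F1. Acetylation (Ac2O, pyridine, DMAP) would give its 3-O-acetate F2. Me3SiOTf in CH2Cl2 at −78 °C would ionise F2 at C4, and an excess of 2 would attack through C8 on the face anti to the participating acetate to give 3-O-acetyl-octa-O-benzyl procyanidin B3 F3. n-Bu4NOH in THF would remove the acetate to give octa-O-benzyl procyanidin B3 F4. Esterification of both C3 alcohols with 3 (DCC, DMAP, CH2Cl2) would then give 16.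

Step 4. The magnesium alkoxide of the very electron-rich carbinol may ionise in the flask and capture a second phenolate (over-arylation), or the phenolate may attack para to its oxygen. The fallback sets out from 6 and 7 and returns at 9. It replaces the magnesium phenolate addition by a boron-templated condensation: PhB(OH)2 with catalytic propionic acid in toluene under removal of water would join phenol oxygen, ortho carbon and aldehyde in one cyclic transition state and hold the product as the cyclic phenylboronate (2-phenyl-4H-1,3,2-benzodioxaborin) of the carbinol F5, which cannot ionise. Transesterification with diethanolamine in THF/Et2O would release 9.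

Step 3. The formyl group may enter at C6 instead of C8, or the hindered ring may not be converted fully. The fallback sets out from 2 and returns at 6, fixing the site by halogenation before the gallate is introduced. N-Bromosuccinimide in CH2Cl2 at −78 to 0 °C would give 8-bromo-5,7,3',4'-tetra-O-benzylcatechin F6. tert-Butyldimethylsilyl chloride and imidazole in DMF would give its 3-O-silyl ether F7. Bromine–lithium exchange with n-BuLi in THF at −78 °C and quenching with DMF would give the 8-formyl 3-O-silyl ether F8. Bu4NF in THF would give 8-formyl-5,7,3',4'-tetra-O-benzylcatechin F9, and esterification with 3 (DCC, DMAP) would give 6.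

**Further compounds**

F1 | step 8 | (2R,3S,4S)-4-(2-ethoxyethoxy)-5,7,3',4'-tetra-O-benzylcatechin | O[C@H]1[C@@H](OCCOCC)c2c(OCc9ccccc9)cc(OCc9ccccc9)cc2O[C@@H]1c1ccc(OCc9ccccc9)c(OCc9ccccc9)c1
F2 | step 8 | (2R,3S,4S)-3-O-acetyl-4-(2-ethoxyethoxy)-5,7,3',4'-tetra-O-benzylcatechin | CC(=O)O[C@H]1[C@@H](OCCOCC)c2c(OCc9ccccc9)cc(OCc9ccccc9)cc2O[C@@H]1c1ccc(OCc9ccccc9)c(OCc9ccccc9)c1
F3 | step 8 | 3-O-acetyl-octa-O-benzyl procyanidin B3 (acetate on the upper unit, lower C3 alcohol free) | CC(=O)O[C@H]1[C@H](c2c(OCc9ccccc9)cc(OCc9ccccc9)c3c2O[C@H](c7ccc(OCc9ccccc9)c(OCc9ccccc9)c7)[C@@H](O)C3)c2c(OCc9ccccc9)cc(OCc9ccccc9)cc2O[C@@H]1c7ccc(OCc9ccccc9)c(OCc9ccccc9)c7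
F4 | step 8 | octa-O-benzyl procyanidin B3 (both C3 alcohols free) | O[C@H]1[C@H](c2c(OCc9ccccc9)cc(OCc9ccccc9)c3c2O[C@H](c7ccc(OCc9ccccc9)c(OCc9ccccc9)c7)[C@@H](O)C3)c2c(OCc9ccccc9)cc(OCc9ccccc9)cc2O[C@@H]1c7ccc(OCc9ccccc9)c(OCc9ccccc9)c7
F5 | step 4 | cyclic phenylboronate of 9 (5,7-bis(benzyloxy)-2-phenyl-4H-1,3,2-benzodioxaborin carrying C8 of the flavan of 4 at C4; both epimers, one drawn) | c1ccccc1B1O[C@H](c2c(OCc9ccccc9)cc(OCc9ccccc9)c3c2O[C@H](c7ccc(OCc9ccccc9)c(OCc9ccccc9)c7)[C@@H](OC(=O)c8cc(OCc9ccccc9)c(OCc9ccccc9)c(OCc9ccccc9)c8)C3)c2c(OCc9ccccc9)cc(OCc9ccccc9)cc2O1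
F6 | step 3 | 8-bromo-5,7,3',4'-tetra-O-benzyl-(+)-catechin | O[C@H]1Cc2c(OCc9ccccc9)cc(OCc9ccccc9)c(Br)c2O[C@@H]1c1ccc(OCc9ccccc9)c(OCc9ccccc9)c1
F7 | step 3 | 8-bromo-3-O-(tert-butyldimethylsilyl)-5,7,3',4'-tetra-O-benzyl-(+)-catechin | CC(C)(C)[Si](C)(C)O[C@H]1Cc2c(OCc9ccccc9)cc(OCc9ccccc9)c(Br)c2O[C@@H]1c1ccc(OCc9ccccc9)c(OCc9ccccc9)c1
F8 | step 3 | 8-formyl-3-O-(tert-butyldimethylsilyl)-5,7,3',4'-tetra-O-benzyl-(+)-catechin | CC(C)(C)[Si](C)(C)O[C@H]1Cc2c(OCc9ccccc9)cc(OCc9ccccc9)c(C=O)c2O[C@@H]1c1ccc(OCc9ccccc9)c(OCc9ccccc9)c1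
F9 | step 3 | 8-formyl-5,7,3',4'-tetra-O-benzyl-(+)-catechin | O[C@H]1Cc2c(OCc9ccccc9)cc(OCc9ccccc9)c(C=O)c2O[C@@H]1c1ccc(OCc9ccccc9)c(OCc9ccccc9)c1
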